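**Assumption:** the target SMILES contains no stereocentre and no stereogenic double bond. The compound is achiral, so the "single enantiomer" is the compound itself. Stereocentres in intermediates are racemic and are all erased before the end.

## Retrosynthetic overview
1. The last operation is a global O-debenzylation. Ring A is not taken from an arene but is built last, by a Danheiser benzannulation (trisubstituted cyclobutenone + methoxyacetylene) that sets all five substituents and the OH/OMe difference in one step.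
2. The cyclobutenone comes from Grignard 1,2-addition and carbonyl transposition on a locally symmetric 3-ethoxy-2,4-dibenzylcyclobutenone, which attaches the ring B arm.
3. That vinylogous ester comes from thermal self-condensation of one ynol ether (retro-ene to a ketene, then [2+2]). The ynol ether comes from ethoxyacetylene and 4-(benzyloxy)benzyl chloride.
4. The ring B arm comes from 2-(3-hydroxyphenyl)ethanol and 4-hydroxybenzaldehyde by oxa-Pictet–Spengler cyclisation and hydrogenolysis, where a temporary isochroman ring places the benzyl group.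
5. Ring order: the temporary isochroman (formed, then opened) and the first cyclobutenone are made in parallel. A second cyclobutenone forms inside the cascade, and ring A forms last. The other four benzene rings are bought.

## Route

Step 1
Reactants: 1 ethoxyacetylene; 2 4-(benzyloxy)benzyl chloride
Product: 4 1-(benzyloxy)-4-(3-ethoxyprop-2-yn-1-yl)benzene, via lithium ethoxyacetylide 3 (not isolated)
Conditions: n-BuLi (1.05 equiv), THF, −78 °C; then 2, DMPU, −78 °C → rt; Et3N-deactivated silica
Reagents that add atoms: none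
Why: This is an SN2 acetylide alkylation in which the lithium acetylide of an ynol ether displaces chloride from a very reactive p-alkoxybenzyl chloride in a dipolar cosolvent, and no stereocentre is formed.

Step 2
Reactants: 4 1-(benzyloxy)-4-(3-ethoxyprop-2-yn-1-yl)benzene (two molecules)
Product: 6 2,4-bis[4-(benzyloxy)benzyl]-3-ethoxycyclobut-2-en-1-one (racemic), via [4-(benzyloxy)benzyl]ketene 5 (not isolated)
Conditions: xylenes (1 M), 120 °C, N2 sweep, 6 h
Reagents that add atoms: none
Why: Retro-ene loss of ethene from the ethyl alkynyl ether releases the aldoketene slowly in an excess of the same electron-rich alkyne, which traps it in a regiospecific ketene–ynol ether [2+2] cycloaddition (alkyne β-carbon to ketene carbonyl carbon), so both benzyl arms of ring A come from one building block and the racemic C4 centre is erased in step 8.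

Step 3
Reactants: 7 2-(3-hydroxyphenyl)ethanol; 8 4-hydroxybenzaldehyde
Product: 10 3-(2-hydroxyethyl)-4-(4-hydroxybenzyl)phenol, via 1-(4-hydroxyphenyl)isochroman-6-ol 9 (not isolated)
Conditions: p-TsOH·H2O (10 mol %), MeOH, rt, 24 h; then 10% Pd/C, H2 (1 atm), rt, 12 h
Reagents that add atoms: none
Why: The oxa-Pictet–Spengler cyclisation is directed by the tether to the position para to the phenol OH, and acid-assisted catalytic hydrogenolysis of the doubly benzylic C1–O bond then leaves the 4-hydroxybenzyl group ortho to the hydroxyethyl chain while removing the racemic C1 centre of 9.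

Step 4
Reactants: 10 3-(2-hydroxyethyl)-4-(4-hydroxybenzyl)phenol
Product: 11 2-{5-(benzyloxy)-2-[4-(benzyloxy)benzyl]phenyl}ethanol
Conditions: BnBr (2.2 equiv), K2CO3 (2.5 equiv), acetone, reflux
Reagents that add atoms: benzyl bromide, BrCc1ccccc1
Why: In this Williamson ether synthesis K2CO3 ionises only the two phenols, so the primary alcohol stays free.

Step 5
Reactants: 11 2-{5-(benzyloxy)-2-[4-(benzyloxy)benzyl]phenyl}ethanol
Product: 12 4-(benzyloxy)-1-[4-(benzyloxy)benzyl]-2-(2-bromoethyl)benzene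
Conditions: CBr4, PPh3, CH2Cl2, 0 °C
Reagents that add atoms: carbon tetrabromide, BrC(Br)(Br)Br
Why: The Appel reaction converts an unhindered primary alcohol into the bromide under neutral conditions that leave the aryl benzyl ethers untouched.

Step 6
Reactants: 12 4-(benzyloxy)-1-[4-(benzyloxy)benzyl]-2-(2-bromoethyl)benzene; 6 2,4-bis[4-(benzyloxy)benzyl]-3-ethoxycyclobut-2-en-1-one
Product: 15 2,4-bis[4-(benzyloxy)benzyl]-3-(2-{5-(benzyloxy)-2-[4-(benzyloxy)benzyl]phenyl}ethyl)cyclobut-2-en-1-one (racemic), via Grignard reagent 13 (not isolated), via cyclobutenol adduct 14 (not isolated)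
Conditions: Mg, THF, 35 °C; then 6, THF, −78 → 0 °C; then 1 M aq HCl, THF, rt
Reagents that add atoms: water, O
Why: Grignard 1,2-addition to the strained vinylogous ester, which cannot enolise because that would give an antiaromatic cyclobutadienolate, is followed by acid hydrolysis with a Stork–Danheiser-type carbonyl transposition, and since C2 and C4 of 6 carry the same group only one constitution results, the stereocentres being inconsequential.

Step 7
Reactants: 16 chloroacetaldehyde dimethyl acetal
Product: 19 methoxyacetylene (kept as a cold toluene solution), via 1-chloro-2-methoxyethene 17 (not isolated), via sodium methoxyacetylide 18 (not isolated)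
Conditions: NaNH2 (3.1 equiv), liq. NH3, −33 °C; then ice-cold H2O; distil (bp 23 °C) into PhMe at −78 °C
Reagents that add atoms: none
Why: This is the classical alkoxyacetylene synthesis, in which two successive base-induced eliminations (of methanol, then of HCl) give the acetylide that is protonated on quench.

Step 8
Reactants: 15 2,4-bis[4-(benzyloxy)benzyl]-3-(2-{5-(benzyloxy)-2-[4-(benzyloxy)benzyl]phenyl}ethyl)cyclobut-2-en-1-one; 19 methoxyacetylene
Product: 24 2,4-bis[4-(benzyloxy)benzyl]-3-(2-{5-(benzyloxy)-2-[4-(benzyloxy)benzyl]phenyl}ethyl)-5-methoxyphenol, via vinylketene 20 (not isolated), via vinylcyclobutenone 21 (not isolated), via dienylketene 22 (not isolated), via cyclohexadienone 23 (not isolated)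
Conditions: 19 (3 equiv), PhMe, sealed tube, 80 °C, 12 h, then 130 °C, 6 h
Reagents that add atoms: none
Why: In the Danheiser benzannulation a 4π electrocyclic opening of 15 (C4 benzyl group rotating outward), a regiospecific [2+2] of the ketene and the ynol ether, a reversible 4π opening, a 6π electrocyclisation and tautomerisation put the ketene oxygen on as the free OH, the alkyne CH next to it and OMe meta to it, while methoxyacetylene cannot lose an alkene by retro-ene and all transient stereocentres disappear on aromatisation.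

Step 9
Reactants: 24 2,4-bis[4-(benzyloxy)benzyl]-3-(2-{5-(benzyloxy)-2-[4-(benzyloxy)benzyl]phenyl}ethyl)-5-methoxyphenol
Product: 25 2,4-bis(4-hydroxybenzyl)-3-{2-[5-hydroxy-2-(4-hydroxybenzyl)phenyl]ethyl}-5-methoxyphenol (target CNP0147493.0)
Conditions: H2 (1 atm), 10% Pd/C, EtOAc–MeOH, rt
Reagents that add atoms: none
Why: Catalytic hydrogenolysis cleaves the four aryl benzyl ether C–O bonds, while the diarylmethane C–C bonds, the methyl ether and the ethano bridge are inert.

## Compound list
1 | ethoxyacetylene | C#COCC | starting material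
2 | 4-(benzyloxy)benzyl chloride | ClCc1ccc(OCc2ccccc2)cc1 | starting material
3 | lithium ethoxyacetylide | [Li]C#COCC | intermediate
4 | 1-(benzyloxy)-4-(3-ethoxyprop-2-yn-1-yl)benzene | CCOC#CCc1ccc(OCc2ccccc2)cc1 | intermediate
5 | [4-(benzyloxy)benzyl]ketene | O=C=CCc1ccc(OCc2ccccc2)cc1 | intermediate
6 | 2,4-bis[4-(benzyloxy)benzyl]-3-ethoxycyclobut-2-en-1-one (racemic) | CCOC1=C(Cc2ccc(OCc3ccccc3)cc2)C(=O)C1Cc1ccc(OCc2ccccc2)cc1 | intermediate
7 | 2-(3-hydroxyphenyl)ethanol | OCCc1cccc(O)c1 | starting material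
8 | 4-hydroxybenzaldehyde | O=Cc1ccc(O)cc1 | starting material
9 | 1-(4-hydroxyphenyl)isochroman-6-ol (racemic) | Oc1ccc(cc1)C1OCCc2cc(O)ccc12 | intermediate
10 | 3-(2-hydroxyethyl)-4-(4-hydroxybenzyl)phenol | OCCc1cc(O)ccc1Cc1ccc(O)cc1 | intermediate
11 | 2-{5-(benzyloxy)-2-[4-(benzyloxy)benzyl]phenyl}ethanol | OCCc1cc(OCc2ccccc2)ccc1Cc1ccc(OCc2ccccc2)cc1 | intermediate
12 | 4-(benzyloxy)-1-[4-(benzyloxy)benzyl]-2-(2-bromoethyl)benzene | BrCCc1cc(OCc2ccccc2)ccc1Cc1ccc(OCc2ccccc2)cc1 | intermediate
13 | 2-{5-(benzyloxy)-2-[4-(benzyloxy)benzyl]phenyl}ethylmagnesium bromide | Br[Mg]CCc1cc(OCc2ccccc2)ccc1Cc1ccc(OCc2ccccc2)cc1 | intermediate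
14 | 2,4-bis[4-(benzyloxy)benzyl]-1-(2-{5-(benzyloxy)-2-[4-(benzyloxy)benzyl]phenyl}ethyl)-3-ethoxycyclobut-2-en-1-ol (diastereomer mixture, racemic; formed as its bromomagnesium alkoxide) | CCOC1=C(Cc2ccc(OCc3ccccc3)cc2)C(O)(CCc2cc(OCc3ccccc3)ccc2Cc2ccc(OCc3ccccc3)cc2)C1Cc1ccc(OCc2ccccc2)cc1 | intermediate
15 | 2,4-bis[4-(benzyloxy)benzyl]-3-(2-{5-(benzyloxy)-2-[4-(benzyloxy)benzyl]phenyl}ethyl)cyclobut-2-en-1-one (racemic) | O=C1C(Cc2ccc(OCc3ccccc3)cc2)=C(CCc2cc(OCc3ccccc3)ccc2Cc2ccc(OCc3ccccc3)cc2)C1Cc1ccc(OCc2ccccc2)cc1 | intermediate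
16 | chloroacetaldehyde dimethyl acetal | COC(CCl)OC | starting material
17 | 1-chloro-2-methoxyethene | COC=CCl | intermediate
18 | sodium methoxyacetylide | COC#C[Na] | intermediate
19 | methoxyacetylene | COC#C | intermediate
20 | vinylketene from 4π opening of 15, (E) at the trisubstituted alkene | O=C=C(Cc1ccc(OCc2ccccc2)cc1)/C(CCc1cc(OCc2ccccc2)ccc1Cc1ccc(OCc2ccccc2)cc1)=C/Cc1ccc(OCc2ccccc2)cc1 | intermediate
21 | 4-alkenyl-4-[4-(benzyloxy)benzyl]-3-methoxycyclobut-2-en-1-one, the [2+2] adduct of 20 and 19 (racemic) | O=C1C=C(OC)C1(Cc1ccc(OCc2ccccc2)cc1)/C(CCc1cc(OCc2ccccc2)ccc1Cc1ccc(OCc2ccccc2)cc1)=C/Cc1ccc(OCc2ccccc2)cc1 | intermediate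
22 | dienylketene from 4π opening of 21, ketene arm and alkenyl arm cis on the enol-ether alkene | O=C=C/C(OC)=C(Cc1ccc(OCc2ccccc2)cc1)\C(CCc1cc(OCc2ccccc2)ccc1Cc1ccc(OCc2ccccc2)cc1)=C\Cc1ccc(OCc2ccccc2)cc1 | intermediate
23 | cyclohexa-2,4-dien-1-one tautomer of 24 (racemic) | O=C1C=C(OC)C(Cc2ccc(OCc3ccccc3)cc2)=C(CCc2cc(OCc3ccccc3)ccc2Cc2ccc(OCc3ccccc3)cc2)C1Cc1ccc(OCc2ccccc2)cc1 | intermediate
24 | 2,4-bis[4-(benzyloxy)benzyl]-3-(2-{5-(benzyloxy)-2-[4-(benzyloxy)benzyl]phenyl}ethyl)-5-methoxyphenol | COc1cc(O)c(Cc2ccc(OCc3ccccc3)cc2)c(CCc2cc(OCc3ccccc3)ccc2Cc2ccc(OCc3ccccc3)cc2)c1Cc1ccc(OCc2ccccc2)cc1 | intermediate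
25 | 2,4-bis(4-hydroxybenzyl)-3-{2-[5-hydroxy-2-(4-hydroxybenzyl)phenyl]ethyl}-5-methoxyphenol (achiral) | COc1cc(O)c(Cc2ccc(O)cc2)c(CCc2cc(O)ccc2Cc2ccc(O)cc2)c1Cc1ccc(O)cc1 | target

## Step count and risks
Total step count: 9. Longest linear sequence: 6 (steps 3, 4, 5, 6, 8, 9).

**Step 8 (benzannulation).**
- Risks: the ketene carbon of 20 is fully substituted, methoxyacetylene is volatile and polymerises easily, and phenol 24 can be acylated by 20.
- Fallback: this gives up the de novo ring and takes ring A from an arene. It sets out from Grignard reagent 13 (made from 12) and chloride 2, and comes back to the route at 25.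
- Commercial 3-bromo-5-methoxyphenol is benzylated (BnBr, K2CO3, acetone) to 1-(benzyloxy)-3-bromo-5-methoxybenzene F1.
- Kumada coupling of 13 and F1 (NiCl2(dppp), THF) gives 1-(benzyloxy)-3-(2-{5-(benzyloxy)-2-[4-(benzyloxy)benzyl]phenyl}ethyl)-5-methoxybenzene F2.
- Twofold Friedel–Crafts benzylation of F2 by 2 (2.1 equiv, catalytic ZnCl2, CH2Cl2, 0 °C) gives the pentabenzyl ether of the target F3. It occurs at the two most activated ring A positions, each para to one alkoxy group and ortho to the other, flanking the bridge.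
- Hydrogenolysis of F3 (H2, 10% Pd/C) gives 25.

**Step 2 (thermal self-condensation).**
- Risks: ketene 5 may dimerise, or 6 may open at 120 °C and consume more 4.
- Fallback: this separates ketene generation from ynol ether thermolysis. It sets out from 4 and comes back at 6.
- Commercial 3-[4-(benzyloxy)phenyl]propanoic acid is converted by (COCl)2 and catalytic DMF into 3-[4-(benzyloxy)phenyl]propanoyl chloride F4.
- Slow addition of Et3N to F4 and 4 in CH2Cl2 at room temperature forms ketene 5 by dehydrochlorination. Compound 4 then captures 5 in the same [2+2] sense to give 6, well below the temperature at which 4 or 6 reacts thermally.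

**Step 6 (Grignard addition and transposition).**
- Risks: the carbonyl group is flanked by two benzyl-bearing carbons, Wurtz coupling of 12 can occur, and adduct 14 may open instead of hydrolysing.
- Fallback: this replaces addition and transposition by cross-coupling at the β-carbon. It sets out from 6 and 12 and comes back at 15.
- Compound 6 is hydrolysed (2 M HCl, THF, 50 °C) to 2,4-bis[4-(benzyloxy)benzyl]-3-hydroxycyclobut-2-en-1-one F5.
- F5 is converted by Tf2O and pyridine (CH2Cl2, −78 °C) into 2,4-bis[4-(benzyloxy)benzyl]-3-oxocyclobut-1-en-1-yl trifluoromethanesulfonate F6.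
- Bromide 12 is turned by Zn dust and LiCl (THF) into 2-{5-(benzyloxy)-2-[4-(benzyloxy)benzyl]phenyl}ethylzinc bromide F7.
- Negishi coupling of F7 and F6 (Pd(OAc)2, SPhos, THF, rt) gives 15 without any attack on the carbonyl group.

## Further compounds
F1 | step 8 | 1-(benzyloxy)-3-bromo-5-methoxybenzene | COc1cc(Br)cc(OCc2ccccc2)c1
F2 | step 8 | 1-(benzyloxy)-3-(2-{5-(benzyloxy)-2-[4-(benzyloxy)benzyl]phenyl}ethyl)-5-methoxybenzene | COc1cc(OCc2ccccc2)cc(CCc2cc(OCc3ccccc3)ccc2Cc2ccc(OCc3ccccc3)cc2)c1
F3 | step 8 | pentabenzyl ether of the target (O-benzyl derivative of 24) | COc1cc(OCc2ccccc2)c(Cc2ccc(OCc3ccccc3)cc2)c(CCc2cc(OCc3ccccc3)ccc2Cc2ccc(OCc3ccccc3)cc2)c1Cc1ccc(OCc2ccccc2)cc1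
F4 | step 2 | 3-[4-(benzyloxy)phenyl]propanoyl chloride | O=C(Cl)CCc1ccc(OCc2ccccc2)cc1
F5 | step 6 | 2,4-bis[4-(benzyloxy)benzyl]-3-hydroxycyclobut-2-en-1-one (racemic) | OC1=C(Cc2ccc(OCc3ccccc3)cc2)C(=O)C1Cc1ccc(OCc2ccccc2)cc1
F6 | step 6 | 2,4-bis[4-(benzyloxy)benzyl]-3-oxocyclobut-1-en-1-yl trifluoromethanesulfonate (racemic) | O=C1C(Cc2ccc(OCc3ccccc3)cc2)=C(OS(=O)(=O)C(F)(F)F)C1Cc1ccc(OCc2ccccc2)cc1
F7 | step 6 | 2-{5-(benzyloxy)-2-[4-(benzyloxy)benzyl]phenyl}ethylzinc bromide | Br[Zn]CCc1cc(OCc2ccccc2)ccc1Cc1ccc(OCc2ccccc2)cc1
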